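The route cuts the C12–C13 bond of the hexadecanoyl chain. Carbinol carbon C13 carries two unbranched arms, propyl (C14–C16) and the C2–C12 polymethylene chain, that a reducing agent can hardly tell apart, so C13 is set while the bond is made. A nickel/bis(oxazoline) catalyst joins racemic 1-bromobutyl benzoate to a C12 alkylzinc bromide and converts both enantiomers into the (S)-benzoate in one operation. The zinc reagent carries a tert-butyl ester, orthogonal to the benzoate, so the benzoate protects the C13 hydroxyl until the end. The acyl link to the phloroglucinol ring (ring A) follows by Friedel–Crafts acylation.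

Key step: step 3

Numbering: C1 is the ketone carbon on ring A (the 2,4,6-trihydroxyphenyl ring), C13 the carbinol carbon, C14–C16 the propyl end.
Assumption: tert-butyl 12-bromododecanoate is taken as a purchasable linker-type building block; it replaces a simple alkyl ester so that the chain-end carboxyl can be freed with acid without touching the C13 benzoate.
Ligand: L* = 2,2′-(propane-2,2-diyl)bis(4-phenyl-4,5-dihydrooxazole), single enantiomer; a closely related C2-symmetric bis(oxazoline) may replace it after a short screen.

Step 1
Reactants: 1 butanal; 2 benzoyl bromide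
Product: 3 rac-1-bromobutyl benzoate
Conditions: ZnBr2 (2 mol %), CH2Cl2, −10 °C to rt, N2; no aqueous work-up, used crude after assay against an internal standard
Reagents that add atoms: none
Why: Lewis-acid-catalysed addition of an acyl bromide across an aldehyde C=O (1-haloalkyl ester formation) is a general addition in which every atom of both reactants ends up in 3, and C13 is deliberately formed racemic because step 3 is stereoconvergent.

Step 2
Reactants: 4 tert-butyl 12-bromododecanoate
Product: 5 [12-(tert-butoxy)-12-oxododecyl]zinc bromide
Conditions: Zn dust (1.5 equiv), I2 (5 mol %), DMA, 80 °C; solution decanted, titrated with I2, used directly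
Reagents that add atoms: zinc dust, [Zn]
Why: Oxidative insertion of iodine-activated zinc into a primary alkyl bromide in a polar amide solvent is the standard entry to ester-bearing alkylzinc halides, and the tert-butyl ester is inert to the carbon–zinc bond.

Step 3
Reactants: 3 rac-1-bromobutyl benzoate; 5 [12-(tert-butoxy)-12-oxododecyl]zinc bromide
Product: 6 tert-butyl (S)-13-(benzoyloxy)hexadecanoate
Conditions: NiBr2·glyme (10 mol %), L* (12 mol %), 5 (1.3 equiv), THF/DMA, −10 °C
Reagents that add atoms: none
Why: A monovalent nickel bromide complex of the bis(oxazoline) abstracts bromine from either enantiomer of 3 to give a planar 1-(benzoyloxy)butyl radical, which erases the configuration of the racemate; the divalent alkylnickel complex formed by transmetalation from 5 captures this radical, and C(sp3)–C(sp3) reductive elimination from the resulting trivalent dialkylnickel species forms C12–C13 and returns monovalent nickel. The closest known reaction type is the nickel-catalysed enantioconvergent Negishi-type coupling of racemic 1-haloalkyl esters with primary alkylzinc halides, which gives esters of dialkyl carbinols. No ring is closed. C13 is set by the chiral ligand alone: the catalyst distinguishes the benzoyloxy group, whose carbonyl can bind nickel, from the propyl group (not propyl from the incoming chain), and the ligand enantiomer that gives (S) is fixed in a pilot run by MTPA ester analysis of the alcohol from a debenzoylated sample. The step needs chemoselectivity for the activated C–Br bond over the two ester carbonyls and cross-coupling over homocoupling or β-hydride elimination, which the mild organozinc, the radical-stabilising acyloxy group of 3 and the low temperature are expected to secure.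

Step 4
Reactants: 6 tert-butyl (S)-13-(benzoyloxy)hexadecanoate
Product: 7 (S)-13-(benzoyloxy)hexadecanoic acid
Conditions: TFA/CH2Cl2 (1:3), 0 °C to rt; toluene co-evaporation
Reagents that add atoms: none
Why: Acidolysis of a tert-butyl ester (alkyl–oxygen cleavage through the tert-butyl cation) proceeds at room temperature, while the secondary benzoate cannot ionise under these conditions and the C13 configuration stays untouched.

Step 5
Reactants: 7 (S)-13-(benzoyloxy)hexadecanoic acid; 8 phloroglucinol
Product: 10 (S)-16-oxo-16-(2,4,6-trihydroxyphenyl)hexadecan-4-yl benzoate, via (S)-13-(benzoyloxy)hexadecanoyl chloride 9 (not isolated)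
Conditions: (COCl)2, DMF (cat.), CH2Cl2, 0 °C to rt, evaporate; then 8 (2 equiv), AlCl3 (6 equiv), CH2Cl2/MeNO2, 0 to 40 °C; aq. HCl
Reagents that add atoms: none
Why: Friedel–Crafts C-acylation of the highly nucleophilic, threefold-symmetric ring A by the acid chloride can give only one monoketone, since any aryl ester from O-acylation is funnelled to it by Fries rearrangement under excess AlCl3 and the first acyl group deactivates the ring towards a second one.

Step 6
Reactants: 10 (S)-16-oxo-16-(2,4,6-trihydroxyphenyl)hexadecan-4-yl benzoate
Product: 11 (S)-13-hydroxy-1-(2,4,6-trihydroxyphenyl)hexadecan-1-one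
Conditions: NaOH (2 M aq., 8 equiv), MeOH/THF, argon, rt to 40 °C; then 1 M HCl
Reagents that add atoms: none
Why: Saponification cleaves the benzoate at its acyl–oxygen bond, so the C13–O bond and the (S) configuration are retained, and the aryl ketone, held as its unreactive phenolate under exclusion of air, should survive.

Compound list
1 | butanal | CCCC=O | starting material
2 | benzoyl bromide | O=C(Br)c1ccccc1 | starting material
3 | rac-1-bromobutyl benzoate | CCCC(Br)OC(=O)c1ccccc1 | intermediate
4 | tert-butyl 12-bromododecanoate | CC(C)(C)OC(=O)CCCCCCCCCCCBr | starting material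
5 | [12-(tert-butoxy)-12-oxododecyl]zinc bromide | CC(C)(C)OC(=O)CCCCCCCCCCC[Zn]Br | intermediate
6 | tert-butyl (S)-13-(benzoyloxy)hexadecanoate | CCC[C@H](OC(=O)c1ccccc1)CCCCCCCCCCCC(=O)OC(C)(C)C | intermediate
7 | (S)-13-(benzoyloxy)hexadecanoic acid | CCC[C@H](OC(=O)c1ccccc1)CCCCCCCCCCCC(=O)O | intermediate
8 | phloroglucinol | Oc1cc(O)cc(O)c1 | starting material
9 | (S)-13-(benzoyloxy)hexadecanoyl chloride | CCC[C@H](OC(=O)c1ccccc1)CCCCCCCCCCCC(=O)Cl | intermediate
10 | (S)-16-oxo-16-(2,4,6-trihydroxyphenyl)hexadecan-4-yl benzoate | CCC[C@H](OC(=O)c1ccccc1)CCCCCCCCCCCC(=O)c1c(O)cc(O)cc1O | intermediate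
11 | (S)-13-hydroxy-1-(2,4,6-trihydroxyphenyl)hexadecan-1-one | CCC[C@H](O)CCCCCCCCCCCC(=O)c1c(O)cc(O)cc1O | target

Total step count: 6
Longest linear sequence: 5 steps (4 → 5 → 6 → 7 → 10 → 11; the branch from 1 through 3 is equally long)

Steps most likely to fail

Step 3. Enantiocontrol may be inadequate or of the wrong sense with the chosen ligand, or β-hydride elimination and homocoupling at nickel may outrun cross-coupling. The fallback makes the same C12–C13 bond by reagent-controlled carbonyl addition and sets out from 4. Finkelstein exchange (NaI, acetone, reflux) should give tert-butyl 12-iodododecanoate F1. Iodine–zinc exchange with neat Et2Zn (CuI cat., 50 °C, volatiles removed under vacuum) should give bis[12-(tert-butoxy)-12-oxododecyl]zinc F2. Addition of F2 to butanal 1 in toluene at −20 °C, mediated by Ti(OiPr)4 and catalysed by enantiopure trans-N,N′-bis(trifluoromethanesulfonyl)cyclohexane-1,2-diamine (the enantiomer that delivers the (S)-carbinol), should give tert-butyl (S)-13-hydroxyhexadecanoate F3. Benzoylation (BzCl, pyridine, DMAP, CH2Cl2) would return to the route at 6.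

Step 5. AlCl3 may ionise or cleave the secondary benzoate (erosion of C13, elimination), O-acylation may fail to rearrange, or a second acylation may compete. The fallback avoids any Lewis acid and sets out from 7. TFAA in CH2Cl2 at 0 °C should give (S)-13-(benzoyloxy)hexadecanoic trifluoroacetic anhydride F4 (not isolated). F4 should acylate purchased 1,3,5-tris(benzyloxy)benzene (c1ccccc1COc1cc(OCc2ccccc2)cc(OCc2ccccc2)c1) at rt to give (S)-16-oxo-16-[2,4,6-tris(benzyloxy)phenyl]hexadecan-4-yl benzoate F5. Hydrogenolysis of the three benzyl ethers (H2, 10% Pd/C, EtOAc) would return to the route at 10.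

Step 6. The electron-rich triphenolate may oxidise or undergo retro-acylation in alkali, or hydrolysis of the hindered benzoate may stall in the soapy medium. The fallback reverses the order of unmasking so that the last step is neutral, and sets out from 7. The mixed anhydride (S)-13-(benzoyloxy)hexadecanoic trifluoroacetic anhydride F4 and the ketone (S)-16-oxo-16-[2,4,6-tris(benzyloxy)phenyl]hexadecan-4-yl benzoate F5 are made as above. Saponification of the benzoate of F5 (NaOH, MeOH/THF, 50 °C), with no free phenol present, should give (S)-13-hydroxy-1-[2,4,6-tris(benzyloxy)phenyl]hexadecan-1-one F6. Hydrogenolysis (H2, 10% Pd/C, EtOAc) would then arrive at 11.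

Further compounds
F1 | step 3 | tert-butyl 12-iodododecanoate | CC(C)(C)OC(=O)CCCCCCCCCCCI
F2 | step 3 | bis[12-(tert-butoxy)-12-oxododecyl]zinc | CC(C)(C)OC(=O)CCCCCCCCCCC[Zn]CCCCCCCCCCCC(=O)OC(C)(C)C
F3 | step 3 | tert-butyl (S)-13-hydroxyhexadecanoate | CCC[C@H](O)CCCCCCCCCCCC(=O)OC(C)(C)C
F4 | step 5 | (S)-13-(benzoyloxy)hexadecanoic trifluoroacetic anhydride | CCC[C@H](OC(=O)c1ccccc1)CCCCCCCCCCCC(=O)OC(=O)C(F)(F)F
F5 | step 5 | (S)-16-oxo-16-[2,4,6-tris(benzyloxy)phenyl]hexadecan-4-yl benzoate | CCC[C@H](OC(=O)c1ccccc1)CCCCCCCCCCCC(=O)c1c(OCc2ccccc2)cc(OCc2ccccc2)cc1OCc1ccccc1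
F6 | step 6 | (S)-13-hydroxy-1-[2,4,6-tris(benzyloxy)phenyl]hexadecan-1-one | CCC[C@H](O)CCCCCCCCCCCC(=O)c1c(OCc2ccccc2)cc(OCc2ccccc2)cc1OCc1ccccc1
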